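**Assumption:** Acredinone B has no stereocentres and no configurationally stable axis (achiral), so "single enantiomer" needs no stereocontrol. 4‑Methoxy‑3,5‑dimethylphenol is taken as a catalogue compound (otherwise one step from 4‑bromo‑2,6‑dimethylanisole by Li/B(OMe)3/H2O2).

## Retrosynthetic overview
1. The target is Ar–CH2–C(=O)–Ar with two identical aryl groups, so after MOM removal the central CH2–C(=O) bond is cut into benzylic alcohol 5 and aldehyde 6 (new redox‑neutral dehydrative union); which carbon becomes C=O is irrelevant.
2. Aldehyde 6 comes from alcohol 5 (MnO2); 5 comes from methyl ketone 4 by lateral lithiation and O‑transfer to the methyl ortho to the ketone.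
3. Ketone 4 comes from MOM ether 2 and 2,6‑dimethoxybenzoyl chloride 3 by directed ortho‑metalation/acylation; the C2‑symmetric phenol 1 makes the regiochemistry unambiguous.
4. No carbocycle is built: all four benzene rings are purchased. The only ring formed is a transient isobenzofuran, made and reopened in the key step.

Standard reagents (MOMCl, n‑BuLi, oxaziridine, MnO2, acids) are not numbered.

## Route

**Step 1**
Reactants: 1, 4‑methoxy‑3,5‑dimethylphenol
Product: 2, 2‑methoxy‑5‑(methoxymethoxy)‑1,3‑dimethylbenzene
Conditions: MOMCl, i‑Pr2NEt, CH2Cl2, 0 °C → rt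
Reagents that add atoms: chloromethyl methyl ether, COCCl
Why: Williamson‑type O‑alkylation (MOM protection) of the only OH; the MOM group masks the phenol against strong base and is the directing group for Step 2; no stereocentre.

**Step 2**
Reactants: 2; 3, 2,6‑dimethoxybenzoyl chloride
Product: 4, (2,6‑dimethoxyphenyl)[3‑methoxy‑6‑(methoxymethoxy)‑2,4‑dimethylphenyl]methanone
Conditions: n‑BuLi, TMEDA, THF, 0 °C, 1.5 h; then cannulate into 3 (1.5 equiv), THF, −78 → 0 °C
Reagents that add atoms: none (all new atoms come from reactant 3)
Why: OMOM‑directed ortho‑metalation (the two ortho C–H are equivalent by symmetry), then acylation of the aryllithium; four ortho substituents block over‑addition and inverse addition keeps ArLi from deprotonating the product's ortho‑methyl; no stereocentre.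

**Step 3**
Reactants: 4
Product: 5, (2,6‑dimethoxyphenyl)[2‑(hydroxymethyl)‑3‑methoxy‑6‑(methoxymethoxy)‑4‑methylphenyl]methanone (in equilibrium with its cyclic lactol; purify on Et3N‑deactivated silica)
Conditions: LiTMP (1.3 equiv), THF, −78 °C; then (10‑camphorsulfonyl)oxaziridine, −78 → −40 °C; NH4Cl
Reagents that add atoms: (10‑camphorsulfonyl)oxaziridine, either enantiomer, transfers one O; CC1(C)C2CCC13CS(=O)(=O)N1OC31C2
Why: Carbonyl‑directed lateral lithiation of the methyl ortho to the ketone gives a lithium dienolate (the para methyl is not reached kinetically), and Davis‑type electrophilic hydroxylation at the exocyclic CH2 restores aromaticity; no stereocentre.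

**Step 4**
Reactants: 5 (about 55 % of the batch)
Product: 6, 2‑(2,6‑dimethoxybenzoyl)‑6‑methoxy‑3‑(methoxymethoxy)‑5‑methylbenzaldehyde
Conditions: activated MnO2, CH2Cl2, rt
Reagents that add atoms: none
Why: MnO2 oxidation of the benzylic alcohol (through the open form of the lactol) stops at the aldehyde because the lactol carbon is fully substituted; neutral conditions spare the MOM ether; no stereocentre.

**Step 5 (key step, new)**
Reactants: 5 (1.0 equiv); 6 (1.3 equiv)
Product: 7, 1,2‑bis[2‑(2,6‑dimethoxybenzoyl)‑6‑methoxy‑3‑(methoxymethoxy)‑5‑methylphenyl]ethan‑1‑one (bis‑MOM acredinone B)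
Conditions: CSA (15 mol %), degassed DCE, 40 °C, Ar, dark, 5 added by syringe pump over 4 h; then wet THF, rt; NaHCO3 work‑up (crude may go straight into Step 6, so any MOM loss here is harmless)
Reagents that add atoms: none (net 5 + 6 → 7 + H2O)
Why: Proposed new method: a Brønsted‑acid‑catalysed, redox‑neutral dehydrative union of an o‑aroylbenzyl alcohol with an aldehyde through a transient isobenzofuran. Alcohol 5 closes to its lactol and loses water to give the 1‑aryl‑isobenzofuran, whose free, highly nucleophilic C3–H attacks acid‑activated aldehyde 6 (furan‑type Friedel–Crafts hydroxyalkylation). The resulting furfuryl‑type carbinol ionises, water adds at the aryl‑bearing C1 of the extended oxocarbenium, and ring opening with enol→ketone tautomerisation makes the former CH2OH carbon the C=O and the former CHO carbon the CH2; no stereocentre. Slow addition of 5 and excess 6 suppress isobenzofuran self‑reaction. Closest known chemistry: acid‑promoted formation of 1‑arylisobenzofurans from o‑acylbenzyl alcohols, Friedel–Crafts hydroxyalkylation of furans by aldehydes, and hydrolytic ring opening of 2‑furylcarbinols to 1,4‑dicarbonyls (furfuryl alcohol → levulinate, Marckwald type).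

**Step 6**
Reactants: 7
Product: 8, acredinone B, 1,2‑bis[2‑(2,6‑dimethoxybenzoyl)‑3‑hydroxy‑6‑methoxy‑5‑methylphenyl]ethan‑1‑one
Conditions: 3 M aq. HCl, MeOH–THF, 45 °C; aqueous work‑up
Reagents that add atoms: none
Why: Acid‑catalysed acetal hydrolysis (MOM cleavage, assisted by the ortho carbonyl) frees both phenols while the six aryl methyl ethers survive; MeOH scavenges formaldehyde and the aqueous work‑up returns any isochromene/pyrylium form to the open diketone; no stereocentre.

## Compound list
1 | 4‑methoxy‑3,5‑dimethylphenol | COc1c(C)cc(O)cc1C | starting material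
2 | 2‑methoxy‑5‑(methoxymethoxy)‑1,3‑dimethylbenzene | COCOc1cc(C)c(OC)c(C)c1 | intermediate
3 | 2,6‑dimethoxybenzoyl chloride | COc1cccc(OC)c1C(Cl)=O | starting material
4 | (2,6‑dimethoxyphenyl)[3‑methoxy‑6‑(methoxymethoxy)‑2,4‑dimethylphenyl]methanone | COCOc1cc(C)c(OC)c(C)c1C(=O)c1c(OC)cccc1OC | intermediate
5 | (2,6‑dimethoxyphenyl)[2‑(hydroxymethyl)‑3‑methoxy‑6‑(methoxymethoxy)‑4‑methylphenyl]methanone | COCOc1cc(C)c(OC)c(CO)c1C(=O)c1c(OC)cccc1OC | intermediate
6 | 2‑(2,6‑dimethoxybenzoyl)‑6‑methoxy‑3‑(methoxymethoxy)‑5‑methylbenzaldehyde | COCOc1cc(C)c(OC)c(C=O)c1C(=O)c1c(OC)cccc1OC | intermediate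
7 | bis‑MOM acredinone B | COCOc1cc(C)c(OC)c(CC(=O)c2c(OC)c(C)cc(OCOC)c2C(=O)c2c(OC)cccc2OC)c1C(=O)c1c(OC)cccc1OC | intermediate
8 | acredinone B (achiral) | COc1cccc(OC)c1C(=O)c1c(O)cc(C)c(OC)c1CC(=O)c1c(OC)c(C)cc(O)c1C(=O)c1c(OC)cccc1OC | target

## Summary
Total steps: 6. Longest linear sequence: 6 (1 → 2 → 4 → 5 → 6 → 7 → 8).

Steps most likely to fail, with fallbacks:
1. **Step 5 (new isobenzofuran union).** The isobenzofuran may self‑react or fail to capture the hindered aldehyde. Fallback (known chemistry): deprotonate methyl ketone 4 with LiTMP (lateral lithiation) and add the dienolate to aldehyde 6 (vinylogous aldol), then oxidise the resulting hydroxy ketone/lactol with Dess–Martin periodinane/NaHCO3 to 7.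
2. **Step 2 (intermolecular formation of the tetra‑ortho‑substituted benzophenone).** Fallback: deliver the acyl group intramolecularly. Brominate 1 ortho to OH (NBS), esterify with 3, trigger an anionic Fries 1,3 O→C aroyl shift by Br/Li exchange (n‑BuLi, −78 °C), then MOM‑protect to reach 4.
3. **Step 3 (lateral lithiation/hydroxylation).** Deprotonation may be incomplete or O‑transfer poor. Fallback: photoenolise 4 (365 nm) under O2, reduce the trapped cyclic peroxide (Me2S) to obtain aldehyde 6 directly, and make 5 by aldehyde‑selective NaBH4 reduction of part of 6.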